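**Plan**

1. Ring A is cut last, at C4a–C5 and C8–C8a (Diels–Alder, then aromatization). This works because ring A is a resorcinol-type ring (H on C5 and C6, OH on C7) whose C8 prenyl group lies between O1 and the C7 hydroxyl, while ring C (O1, C2, C3, C4, C4a, C8a) can exist alone as a 2-aryl-2,3-dihydropyran-4-one whose C4a=C8a bond serves as dienophile.
2. Ring C is cut at O1–C8a and C4a–C8a (amide acetal carbon = C8a), at C4–C4a (acylation of a sulfinyl carbanion, its carbon = C4a) and at C2–C3 (acetate aldol). The diene is cut at the allylic C–C bond made by α'-prenylation of an enone.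
3. The ring B aldehyde comes from 4-hydroxybenzaldehyde by double ortho-prenylation and acid closure of one prenyl group to the chroman.
4. Forward order of ring formation: chroman ring of ring B (step 2), ring C (step 5), ring A (step 8).
5. Stereochemistry: C2 (S), the only stereocentre of the target, is set by the catalytic asymmetric aldol of step 3 and is not enolized or ionized afterwards. The sulfinyl group, from (R)-methyl p-tolyl sulfoxide, is a traceless activating group.

Key step: step 8

Assumption: the titanium catalyst built on the (S)-binaphthyl ligand is taken to direct the ketene acetal to the Si face of the ring B aldehyde, giving the (3S)-alcohol; if MTPA ester analysis of the aldol product shows the opposite sense, the (R)-ligand is used and nothing else changes.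

Abbreviation used in names: Ar = 2,2-dimethyl-8-(3-methylbut-2-en-1-yl)chroman-6-yl.

**Step 1**
Reactants: 1 4-hydroxybenzaldehyde; 2 prenyl bromide
Product: 3 4-hydroxy-3,5-bis(3-methylbut-2-en-1-yl)benzaldehyde
Conditions: 2 (2.5 equiv), KOH (10% aq.), 25 °C
Reagents that add atoms: none
Why: In water the phenoxide oxygen is hydrogen-bonded, so the allylic bromide is attacked by the two free ortho carbons (phenoxide C-alkylation, para position blocked by the formyl group), and the excess of bromide serves to alkylate both ortho positions.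

**Step 2**
Reactants: 3 4-hydroxy-3,5-bis(3-methylbut-2-en-1-yl)benzaldehyde
Product: 4 2,2-dimethyl-8-(3-methylbut-2-en-1-yl)chroman-6-carbaldehyde
Conditions: Amberlyst 15, CH2Cl2, 25 °C
Reagents that add atoms: none
Why: Acid-catalysed intramolecular hydroalkoxylation (Markovnikov addition of the phenol OH to one protonated prenyl alkene) closes the 2,2-dimethylchroman, and once the only phenol is consumed the second prenyl group has no nucleophile to cyclize onto.

**Step 3**
Reactants: 4 2,2-dimethyl-8-(3-methylbut-2-en-1-yl)chroman-6-carbaldehyde; 5 1-methoxy-1-(trimethylsilyloxy)ethene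
Product: 7 methyl (3S)-3-Ar-3-hydroxypropanoate, via silyl ether 6 (not isolated)
Conditions: Ti(OiPr)4 (3 mol %), (S)-2-(3-bromo-5-tert-butylsalicylideneamino)-2'-hydroxy-1,1'-binaphthyl (3 mol %), 3,5-di-tert-butylsalicylic acid (3 mol %), Et2O, −10 °C; then citric acid, MeOH, 25 °C
Reagents that add atoms: none
Why: Catalytic enantioselective Mukaiyama acetate aldol, in which the chiral titanium Schiff-base complex binds the aldehyde and exposes one face to the silyl ketene acetal, sets the future C2 as (S), and mild methanolysis of the silyl ether frees the alcohol without ionizing the electron-rich benzylic C–O bond.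

**Step 4**
Reactants: 7 methyl (3S)-3-Ar-3-hydroxypropanoate; 8 (R)-methyl p-tolyl sulfoxide
Product: 10 (4S)-4-Ar-4-hydroxy-1-[(R)-p-tolylsulfinyl]butan-2-one, via lithiated sulfoxide 9 (not isolated)
Conditions: 8 (3.3 equiv), LiN(iPr)2 (3.3 equiv), THF, −78 °C; then 7, −78 to −40 °C; AcOH
Reagents that add atoms: none
Why: Claisen-type acylation of an α-sulfinyl carbanion by an ester is the standard entry to β-keto sulfoxides; one equivalent is spent on the hydroxyl and one on the acidic product, the lithium alkoxide blocks β-elimination, the low temperature suppresses retro-aldol cleavage, and the sulfur configuration is retained.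

**Step 5**
Reactants: 10 (4S)-4-Ar-4-hydroxy-1-[(R)-p-tolylsulfinyl]butan-2-one; 11 N,N-dimethylformamide dimethyl acetal
Product: 13 (2S)-2-Ar-5-[(S)-p-tolylsulfinyl]-2,3-dihydro-4H-pyran-4-one, via enaminone 12 (not isolated)
Conditions: 11 (1.5 equiv), PhMe, 25 °C; then AcOH, 40 °C
Reagents that add atoms: none
Why: The doubly activated methylene condenses with the amide acetal to an α-sulfinyl enaminone whose aminomethylene carbon is attacked by the δ-hydroxyl (6-endo addition–elimination with loss of dimethylamine), the annulation known for δ-hydroxy-β-keto esters and for o-hydroxyaryl β-keto sulfoxides on the way to 3-sulfinylchromones; the C2–O bond is not broken, so C2 stays (S) (the sulfur descriptor changes from R to S by priority only).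

**Step 6**
Reactants: 14 (E)-4-methoxybut-3-en-2-one; 2 prenyl bromide
Product: 16 (E)-1-methoxy-7-methylocta-1,6-dien-3-one, via lithium dienolate 15 (not isolated)
Conditions: LiN(iPr)2, THF, −78 °C; then 2, DMPU, −78 to −20 °C
Reagents that add atoms: none
Why: Kinetic deprotonation at the methyl group, the only enolizable position of the vinylogous ester, gives the α'-enolate, which is alkylated by SN2 attack on the reactive allylic bromide at a temperature where addition of the enolate to unreacted enone is slow.

**Step 7**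
Reactants: 16 (E)-1-methoxy-7-methylocta-1,6-dien-3-one
Product: 17 (1E,3Z)-1-methoxy-7-methyl-3-(trimethylsilyloxy)octa-1,3,6-triene
Conditions: TMSOTf, Et3N, Et2O, 0 °C
Reagents that add atoms: trimethylsilyl trifluoromethanesulfonate, C[Si](C)(C)OS(=O)(=O)C(F)(F)F
Why: Soft enolization with silyl triflate and amine gives the 2-silyloxydiene as the favoured Z silyl enol ether, which places the alkyl chain trans to the methoxyvinyl unit and therefore outward in the s-cis diene, the geometry needed for cycloaddition.

**Step 8**
Reactants: 13 (2S)-2-Ar-5-[(S)-p-tolylsulfinyl]-2,3-dihydro-4H-pyran-4-one; 17 (1E,3Z)-1-methoxy-7-methyl-3-(trimethylsilyloxy)octa-1,3,6-triene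
Product: 20 (2S)-2-Ar-7-hydroxy-8-(3-methylbut-2-en-1-yl)chroman-4-one, via cycloadduct 18 (not isolated), via sulfinyl enone 19 (not isolated)
Conditions: 17 (4 equiv), CH2Cl2, 12 kbar, 25 °C; then 0.1 M HCl, THF, 0 °C; then NaHCO3, PhMe, 80 °C
Reagents that add atoms: none
Why: Under pressure the electron-rich diene 17 adds across C5=C6 of 13 (C4a=C8a of the flavanone) in an asynchronous normal-demand Diels–Alder reaction, its prenyl-bearing terminus bonding to C6 and its methoxy-bearing terminus to the sulfinyl carbon; dilute acid then expels the allylic methoxy group of 18 and hydrolyses the silyl enol ether to enone 19, and at 80 °C the sulfoxide leaves by syn elimination with H8a to a cyclohexadienone that tautomerizes to the C7 phenol. The closest known reaction type is the cycloaddition of 1-methoxy-3-silyloxydienes to α-sulfinyl enones, sulfinylquinones and 3-sulfinylchromones followed by loss of sulfenic acid and methanol; 13 is a further and less reactive member of that dienophile class, which is why pressure is used in place of heat. Ring A, the only ring formed, closes by intermolecular (4+2) cycloaddition that makes C4a–C5 and C8–C8a, followed by two eliminations. No new stereocentre survives: the four carbon centres of 18 are erased on aromatization, the sulfur centre is lost, and C2, set in step 3, is remote and neither enolized nor ionized. Two selectivities are needed: the regiochemistry of the addition, secured by matched polarization (ketone and sulfinyl group make C6 of 13 the electrophilic carbon, the silyl enol ether makes the prenyl-bearing diene terminus the nucleophilic one), and the direction of the sulfoxide elimination, secured by the order of events, because once methanol has left C5 is sp2 and H8a, held cis to sulfur by the suprafacial addition, is the only hydrogen available. The prenyl groups and the acid-sensitive o-prenylphenol of the product are protected by the neutral cycloaddition, the brief cold acid treatment and the bicarbonate buffer during thermolysis.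

**Compound list**

1 | 4-hydroxybenzaldehyde | O=Cc1ccc(O)cc1 | starting material
2 | prenyl bromide (1-bromo-3-methylbut-2-ene) | CC(C)=CCBr | starting material
3 | 4-hydroxy-3,5-bis(3-methylbut-2-en-1-yl)benzaldehyde | CC(C)=CCc1cc(C=O)cc(CC=C(C)C)c1O | intermediate
4 | 2,2-dimethyl-8-(3-methylbut-2-en-1-yl)chroman-6-carbaldehyde | CC(C)=CCc1cc(C=O)cc2c1OC(C)(C)CC2 | intermediate
5 | 1-methoxy-1-(trimethylsilyloxy)ethene | C=C(OC)O[Si](C)(C)C | starting material
6 | methyl (3S)-3-Ar-3-(trimethylsilyloxy)propanoate | CC(C)=CCc1cc([C@@H](O[Si](C)(C)C)CC(=O)OC)cc2c1OC(C)(C)CC2 | intermediate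
7 | methyl (3S)-3-Ar-3-hydroxypropanoate | CC(C)=CCc1cc([C@@H](O)CC(=O)OC)cc2c1OC(C)(C)CC2 | intermediate
8 | (R)-methyl p-tolyl sulfoxide | C[S@@](=O)c1ccc(C)cc1 | starting material
9 | [(R)-p-tolylsulfinyl]methyllithium | [Li]C[S@@](=O)c1ccc(C)cc1 | intermediate
10 | (4S)-4-Ar-4-hydroxy-1-[(R)-p-tolylsulfinyl]butan-2-one | CC(C)=CCc1cc([C@@H](O)CC(=O)C[S@@](=O)c2ccc(C)cc2)cc2c1OC(C)(C)CC2 | intermediate
11 | N,N-dimethylformamide dimethyl acetal | COC(OC)N(C)C | starting material
12 | (5S)-5-Ar-1-(dimethylamino)-5-hydroxy-2-[(S)-p-tolylsulfinyl]pent-1-en-3-one (aminomethylene geometry not assigned) | CC(C)=CCc1cc([C@@H](O)CC(=O)C(=CN(C)C)[S@@](=O)c2ccc(C)cc2)cc2c1OC(C)(C)CC2 | intermediate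
13 | (2S)-2-Ar-5-[(S)-p-tolylsulfinyl]-2,3-dihydro-4H-pyran-4-one | CC(C)=CCc1cc([C@@H]2CC(=O)C([S@@](=O)c3ccc(C)cc3)=CO2)cc2c1OC(C)(C)CC2 | intermediate
14 | (E)-4-methoxybut-3-en-2-one | CO/C=C/C(C)=O | starting material
15 | lithium (3E)-4-methoxybuta-1,3-dien-2-olate | [Li]OC(=C)/C=C/OC | intermediate
16 | (E)-1-methoxy-7-methylocta-1,6-dien-3-one | CO/C=C/C(=O)CCC=C(C)C | intermediate
17 | (1E,3Z)-1-methoxy-7-methyl-3-(trimethylsilyloxy)octa-1,3,6-triene | CO/C=C/C(O[Si](C)(C)C)=C/CC=C(C)C | intermediate
18 | (2S)-2-Ar-5-methoxy-8-(3-methylbut-2-en-1-yl)-4a-[(S)-p-tolylsulfinyl]-7-(trimethylsilyloxy)-2,3,4a,5,8,8a-hexahydro-4H-chromen-4-one (cis-fused; mixture at C4a, C5, C8, C8a) | CC(C)=CCC1C(O[Si](C)(C)C)=CC(OC)C2([S@@](=O)c3ccc(C)cc3)C(=O)C[C@@H](c3cc(CC=C(C)C)c4OC(C)(C)CCc4c3)OC12 | intermediate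
19 | (2S)-2-Ar-8-(3-methylbut-2-en-1-yl)-4a-[(S)-p-tolylsulfinyl]-2,3,8,8a-tetrahydro-4H-chromene-4,7(4aH)-dione (cis-fused; mixture at C4a, C8, C8a) | CC(C)=CCC1C(=O)C=CC2([S@@](=O)c3ccc(C)cc3)C(=O)C[C@@H](c3cc(CC=C(C)C)c4OC(C)(C)CCc4c3)OC12 | intermediate
20 | (2S)-2-Ar-7-hydroxy-8-(3-methylbut-2-en-1-yl)chroman-4-one | CC(C)=CCc1cc([C@@H]2CC(=O)c3ccc(O)c(CC=C(C)C)c3O2)cc2c1OC(C)(C)CC2 | target

Total step count: 8. Longest linear sequence: 6 steps (steps 1, 2, 3, 4, 5 and 8); the diene branch (steps 6 and 7) joins at step 8.

The three steps most likely to fail are, in order of risk, the ring A construction (step 8), the enone prenylation (step 6) and the ring C annulation (step 5).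

Ring A construction, step 8. Three processes may defeat it:
- The cycloaddition may stall, because the dienophile is a vinylogous ester and the nucleophilic diene terminus is substituted.
- Sulfenic acid may be lost toward C5 before methanol has left, which leads to a dienol ether that cannot aromatize.
- Ring C may open by β-elimination of O1 from C8a once the C7 ketone is unmasked.

The fallback sets out from aldehyde 4 and comes back at 20, bringing ring A in ready-made. Commercial 2,4-dihydroxyacetophenone is C-prenylated with 2 (aq. KOH) to 1-[2,4-dihydroxy-3-(3-methylbut-2-en-1-yl)phenyl]ethanone F1. Claisen–Schmidt condensation of F1 with 4 (KOH, EtOH) should give the chalcone (E)-3-Ar-1-[2,4-dihydroxy-3-(3-methylbut-2-en-1-yl)phenyl]prop-2-en-1-one F2. Oxa-Michael ring closure (NaOAc, EtOH, reflux) should give racemic 2-Ar-7-hydroxy-8-(3-methylbut-2-en-1-yl)chroman-4-one F3. Kinetic resolution by asymmetric transfer hydrogenation (RuCl(p-cymene)[(R,R)-TsDPEN], HCO2H/Et3N) is expected to reduce the (2R)-ketone to the cis alcohol (2R,4R)-2-Ar-8-(3-methylbut-2-en-1-yl)chromane-4,7-diol F4 and to leave the (2S)-ketone 20, which is separated by chromatography.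

Enone prenylation, step 6. The lithium enolate may add to unreacted enone (conjugate addition–elimination, oligomers), and the product may be alkylated a second time. The fallback sets out from bromide 2 and comes back at 16, with the enone masked as its acetal. The kinetic lithium enolate (LiN(iPr)2, THF, −78 °C) of commercial 4,4-dimethoxybutan-2-one is alkylated at the methyl carbon with 2 to give 1,1-dimethoxy-7-methyloct-6-en-3-one F5. Base-catalysed loss of methanol from F5 (cat. NaOMe, heat) then releases enone 16.

Ring C annulation, step 5. Under the basic acetal the aldol unit may lose water to the conjugated enone or undergo retro-aldol cleavage, and ring closure of the enaminone may stay incomplete. The fallback sets out from aldehyde 4 and comes back at 13, building ring C first and adding sulfur afterwards.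
- Catalytic asymmetric Mukaiyama aldol addition of commercial (E)-1-methoxy-3-(trimethylsilyloxy)buta-1,3-diene to 4 (Ti(OiPr)4/BINOL of the configuration that gives the (S)-carbinol, Et2O, −20 °C) should give the open-chain adduct (1E,5S)-5-Ar-1-methoxy-5-(trimethylsilyloxy)pent-1-en-3-one F6.
- Trifluoroacetic acid closes F6, with loss of methanol and the silyl group, to (2S)-2-Ar-2,3-dihydro-4H-pyran-4-one F7; the two operations together amount to a stepwise hetero-Diels–Alder reaction.
- Iodine and pyridine (CH2Cl2, 25 °C) convert F7 into (2S)-2-Ar-5-iodo-2,3-dihydro-4H-pyran-4-one F8.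
- Coupling of F8 with 4-methylbenzenethiol (Pd2(dba)3, Xantphos, iPr2NEt, dioxane) gives (2S)-2-Ar-5-(p-tolylthio)-2,3-dihydro-4H-pyran-4-one F9.
- Oxidation of F9 with H2O2 in (CF3)2CHOH, which should leave the prenyl alkene untouched, returns 13 together with its sulfur epimer (2S)-2-Ar-5-[(R)-p-tolylsulfinyl]-2,3-dihydro-4H-pyran-4-one F10. The two are not separated, because both lose sulfur in step 8.

**Further compounds**

F1 | step 8 | 1-[2,4-dihydroxy-3-(3-methylbut-2-en-1-yl)phenyl]ethanone | CC(=O)c1ccc(O)c(CC=C(C)C)c1O
F2 | step 8 | (E)-3-Ar-1-[2,4-dihydroxy-3-(3-methylbut-2-en-1-yl)phenyl]prop-2-en-1-one | CC(C)=CCc1cc(/C=C/C(=O)c2ccc(O)c(CC=C(C)C)c2O)cc2c1OC(C)(C)CC2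
F3 | step 8 | racemic 2-Ar-7-hydroxy-8-(3-methylbut-2-en-1-yl)chroman-4-one | CC(C)=CCc1cc(C2CC(=O)c3ccc(O)c(CC=C(C)C)c3O2)cc2c1OC(C)(C)CC2
F4 | step 8 | (2R,4R)-2-Ar-8-(3-methylbut-2-en-1-yl)chromane-4,7-diol | CC(C)=CCc1cc([C@H]2C[C@@H](O)c3ccc(O)c(CC=C(C)C)c3O2)cc2c1OC(C)(C)CC2
F5 | step 6 | 1,1-dimethoxy-7-methyloct-6-en-3-one | COC(OC)CC(=O)CCC=C(C)C
F6 | step 5 | (1E,5S)-5-Ar-1-methoxy-5-(trimethylsilyloxy)pent-1-en-3-one | CO/C=C/C(=O)C[C@H](O[Si](C)(C)C)c1cc(CC=C(C)C)c2OC(C)(C)CCc2c1
F7 | step 5 | (2S)-2-Ar-2,3-dihydro-4H-pyran-4-one | CC(C)=CCc1cc([C@@H]2CC(=O)C=CO2)cc2c1OC(C)(C)CC2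
F8 | step 5 | (2S)-2-Ar-5-iodo-2,3-dihydro-4H-pyran-4-one | CC(C)=CCc1cc([C@@H]2CC(=O)C(I)=CO2)cc2c1OC(C)(C)CC2
F9 | step 5 | (2S)-2-Ar-5-(p-tolylthio)-2,3-dihydro-4H-pyran-4-one | CC(C)=CCc1cc([C@@H]2CC(=O)C(Sc3ccc(C)cc3)=CO2)cc2c1OC(C)(C)CC2
F10 | step 5 | (2S)-2-Ar-5-[(R)-p-tolylsulfinyl]-2,3-dihydro-4H-pyran-4-one | CC(C)=CCc1cc([C@@H]2CC(=O)C([S@](=O)c3ccc(C)cc3)=CO2)cc2c1OC(C)(C)CC2
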